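Ring A is disconnected as a [3+3] annulation that exploits the 1,3-disposition of its two quaternary carbons (CMe2 and the O-bearing C–CH3) across the ring-fusion CH. Acrylonitrile supplies the CH2–CH2–CHBr bridge; the acyclic partner carries, on the future ring-fusion CH, a methyl ketone and an isopropenyl group. In one flask a ketyl radical adds to the acrylonitrile terminus and a hydrogen-atom-transfer-generated tertiary radical then closes onto the nitrile, so both ring bonds flanking the bridge form and the nitrile carbon emerges as a ketone. This ketone becomes the equatorial bromide via a bromoalkene; ring B (the oxepene) is closed last by the tertiary alkoxide opening a (Z)-vinyl epoxide.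

Key step: step 5

Remark: in step 5 acrylonitrile is the limiting partner (any excess is reduced by SmI2), so none is left when the tertiary radical is generated; hydrazone 12 is written without C=N geometry.

Step 1
Reactants: 1 (S)-4-benzyl-1,3-oxazolidin-2-one; 2 3-methylbut-2-enoyl chloride
Product: 3 (4S)-4-benzyl-3-(3-methylbut-2-enoyl)-1,3-oxazolidin-2-one
Conditions: n-BuLi, THF, −78 °C to 0 °C
Reagents that add atoms: none
Why: N-acylation of the lithiated Evans auxiliary by the acid chloride is a standard imide synthesis that installs the chiral controller without touching the enoyl group.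

Step 2
Reactants: 3 (4S)-4-benzyl-3-(3-methylbut-2-enoyl)-1,3-oxazolidin-2-one; 4 tert-butyl bromoacetate
Product: 5 tert-butyl (3S)-3-{[(4S)-4-benzyl-2-oxo-1,3-oxazolidin-3-yl]carbonyl}-4-methylpent-4-enoate
Conditions: NaN(SiMe3)2, THF, −78 °C; then 4, −78 °C to −40 °C
Reagents that add atoms: none
Why: Evans alkylation of the chelated Z-dienolate (formed by γ-deprotonation) should occur at the α-carbon on the face opposite the benzyl group, which sets the (S) center that becomes the ring-fusion CH and leaves the deconjugated isopropenyl group.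

Step 3
Reactants: 5 tert-butyl (3S)-3-{[(4S)-4-benzyl-2-oxo-1,3-oxazolidin-3-yl]carbonyl}-4-methylpent-4-enoate
Product: 6 tert-butyl (3S)-3-[methoxy(methyl)carbamoyl]-4-methylpent-4-enoate
Conditions: MeNH(OMe)·HCl, AlMe3, CH2Cl2, 0 °C
Reagents that add atoms: N,O-dimethylhydroxylamine hydrochloride, CNOC.Cl
Why: Aluminium-amide transamination of the exocyclic imide carbonyl (Weinreb amide formation) should release the auxiliary without epimerization and leave the tert-butyl ester alone.

Step 4
Reactants: 6 tert-butyl (3S)-3-[methoxy(methyl)carbamoyl]-4-methylpent-4-enoate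
Product: 7 tert-butyl (3S)-3-acetyl-4-methylpent-4-enoate
Conditions: MeMgBr, THF, −78 °C to 0 °C; cold NH4Cl quench
Reagents that add atoms: methylmagnesium bromide, C[Mg]Br
Why: The Weinreb ketone synthesis stops at the methyl ketone through the chelated tetrahedral intermediate, and the cold buffered quench should keep the α-center and the β,γ-alkene in place.

Step 5
Reactants: 7 tert-butyl (3S)-3-acetyl-4-methylpent-4-enoate; 8 acrylonitrile
Product: 11 tert-butyl 2-[(1S,6S)-6-hydroxy-2,2,6-trimethyl-3-oxocyclohexyl]acetate, via hydroxy nitrile 9 (not isolated), via ketimine 10 (not isolated)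
Conditions: SmI2, t-BuOH, THF, −78 °C to 0 °C; then EtOH, Fe(acac)3 (cat.), PhSiH3, 60 °C (same flask); aq. HCl
Reagents that add atoms: water, O
Why: SmI2 reduces the methyl ketone to a ketyl radical that adds to the CH2 terminus of acrylonitrile, and a second electron transfer with protonation gives nitrile 9, which makes the bond between the carbinol carbon and its ring CH2 neighbour; in the same flask hydrogen-atom transfer from the iron hydride (from Fe(acac)3 and PhSiH3) to the CH2 of the isopropenyl group gives the tertiary radical, which adds to the nitrile carbon, and the iminyl radical is reduced to ketimine 10 and hydrolysed on work-up, which makes the bond between the CMe2 carbon and the future CHBr carbon. The closest known reaction types are the SmI2 ketyl–olefin coupling of ketones with acrylonitrile and the metal-hydride hydrogen-atom-transfer cyclization of alkenyl nitriles to cyclic ketones. The cyclohexane ring closes in the 6-exo-dig mode. The new carbinol stereocenter is controlled by the adjacent (S) center through Felkin–Anh addition anti to the isopropenyl group (samarium chelation to the ester predicts the same face), while the CMe2 carbon is not stereogenic and the existing center is not enolized under these non-basic conditions. The step needs chemoselectivity, which the substrate secures because SmI2 reduces only the ketone and the iron hydride engages only the 1,1-disubstituted alkene, and it needs ring closure to outrun simple reduction of the tertiary radical, which the fully substituted carbinol carbon favours through the gem-disubstituent effect.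

Step 6
Reactants: 11 tert-butyl 2-[(1S,6S)-6-hydroxy-2,2,6-trimethyl-3-oxocyclohexyl]acetate
Product: 13 tert-butyl 2-[(1S,6S)-3-bromo-6-hydroxy-2,2,6-trimethylcyclohex-3-en-1-yl]acetate, via hydrazone 12 (not isolated)
Conditions: N2H4·H2O, Et3N, EtOH, 80 °C; then NBS, 1,1,3,3-tetramethylguanidine, CH2Cl2, 0 °C
Reagents that add atoms: hydrazine hydrate, NN.O; N-bromosuccinimide, O=C1CCC(=O)N1Br
Why: The Barton vinyl halide synthesis (oxidation of the hydrazone through the diazo compound, bromination and loss of N2 and a proton) can place the double bond only toward the single α-CH2, so one bromoalkene regioisomer should form.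

Step 7
Reactants: 13 tert-butyl 2-[(1S,6S)-3-bromo-6-hydroxy-2,2,6-trimethylcyclohex-3-en-1-yl]acetate
Product: 14 tert-butyl 2-[(1S,3S,6S)-3-bromo-6-hydroxy-2,2,6-trimethylcyclohexyl]acetate
Conditions: Mn(dpm)3 (cat.), PhSiH3, t-BuOOH, i-PrOH, 22 °C
Reagents that add atoms: none
Why: Metal-hydride hydrogen-atom-transfer hydrogenation keeps the C–Br bond, hydrogen adds to the ring CH to give the bromine-stabilized radical, and its axial quench from the face opposite the two axial methyl groups should give the thermodynamically favoured equatorial (S) bromide.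

Step 8
Reactants: 14 tert-butyl 2-[(1S,3S,6S)-3-bromo-6-hydroxy-2,2,6-trimethylcyclohexyl]acetate
Product: 15 tert-butyl 2-[(1S,3S,6S)-3-bromo-2,2,6-trimethyl-6-(trimethylsilyloxy)cyclohexyl]acetate
Conditions: N-(trimethylsilyl)imidazole, CH2Cl2, 40 °C
Reagents that add atoms: N-(trimethylsilyl)imidazole, C[Si](C)(C)n1ccnc1
Why: Silylation with the neutral silyl-imidazole reagent should mask the hindered tertiary alcohol (to stop later oxa-Michael closure onto the enoate and enone) without cleaving the tert-butyl ester.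

Step 9
Reactants: 15 tert-butyl 2-[(1S,3S,6S)-3-bromo-2,2,6-trimethyl-6-(trimethylsilyloxy)cyclohexyl]acetate
Product: 16 2-[(1S,3S,6S)-3-bromo-2,2,6-trimethyl-6-(trimethylsilyloxy)cyclohexyl]acetaldehyde
Conditions: i-Bu2AlH, CH2Cl2, −78 °C
Reagents that add atoms: none
Why: Partial reduction of the ester with diisobutylaluminium hydride should stop at the aldehyde because the aluminium hemiacetal survives at −78 °C until the quench.

Step 10
Reactants: 16 2-[(1S,3S,6S)-3-bromo-2,2,6-trimethyl-6-(trimethylsilyloxy)cyclohexyl]acetaldehyde; 17 methyl 2-[bis(2,2,2-trifluoroethoxy)phosphoryl]propanoate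
Product: 18 methyl (2Z)-4-[(1S,3S,6S)-3-bromo-2,2,6-trimethyl-6-(trimethylsilyloxy)cyclohexyl]-2-methylbut-2-enoate
Conditions: KN(SiMe3)2, 18-crown-6, THF, −78 °C
Reagents that add atoms: none
Why: The Still–Gennari olefination with the electron-poor phosphonate under dissociating conditions eliminates kinetically from the syn adduct, which should give the (Z)-trisubstituted enoate needed for a cis ring alkene.

Step 11
Reactants: 18 methyl (2Z)-4-[(1S,3S,6S)-3-bromo-2,2,6-trimethyl-6-(trimethylsilyloxy)cyclohexyl]-2-methylbut-2-enoate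
Product: 19 (3Z)-5-[(1S,3S,6S)-3-bromo-2,2,6-trimethyl-6-(trimethylsilyloxy)cyclohexyl]-1-chloro-3-methylpent-3-en-2-one
Conditions: ICH2Cl, MeLi·LiBr, THF, −78 °C
Reagents that add atoms: chloroiodomethane, ClCI
Why: Acylation of chloromethyllithium by the ester (carbenoid homologation) gives a tetrahedral adduct that is stable at −78 °C and collapses to the chloromethyl ketone only on quench, so neither a second addition nor attack on the alkyl bromide is expected.

Step 12
Reactants: 19 (3Z)-5-[(1S,3S,6S)-3-bromo-2,2,6-trimethyl-6-(trimethylsilyloxy)cyclohexyl]-1-chloro-3-methylpent-3-en-2-one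
Product: 20 (2S,3Z)-5-[(1S,3S,6S)-3-bromo-2,2,6-trimethyl-6-(trimethylsilyloxy)cyclohexyl]-1-chloro-3-methylpent-3-en-2-ol
Conditions: (S)-2-methyl-CBS-oxazaborolidine (cat.), catecholborane, toluene, −78 °C
Reagents that add atoms: none
Why: The Corey–Bakshi–Shibata reduction delivers hydride to the ketone bound anti to the larger alkenyl group, which should set the (S) carbinol by catalyst control and spare the alkene (1,2-reduction).

Step 13
Reactants: 20 (2S,3Z)-5-[(1S,3S,6S)-3-bromo-2,2,6-trimethyl-6-(trimethylsilyloxy)cyclohexyl]-1-chloro-3-methylpent-3-en-2-ol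
Product: 23 [(2R,5aS,7S,9aS)-7-bromo-3,6,6,9a-tetramethyl-2,5,5a,6,7,8,9,9a-octahydro-1-benzoxepin-2-yl]methanol, via diol 21 (not isolated), via epoxy alcohol 22 (not isolated)
Conditions: n-Bu4NF, THF, 0 °C; then KOt-Bu, 50 °C
Reagents that add atoms: none
Why: Fluoride desilylation and Williamson epoxide closure (retention at the carbinol carbon) should be followed by 7-exo-tet opening of the allylically activated epoxide carbon by the tertiary alkoxide with inversion, which gives the (R) ether center of the oxepene while the (Z)-alkene holds the two ends close.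

Step 14
Reactants: 23 [(2R,5aS,7S,9aS)-7-bromo-3,6,6,9a-tetramethyl-2,5,5a,6,7,8,9,9a-octahydro-1-benzoxepin-2-yl]methanol
Product: 24 palisadin B, (2R,5aS,7S,9aS)-7-bromo-2-(bromomethyl)-3,6,6,9a-tetramethyl-2,5,5a,6,7,8,9,9a-octahydro-1-benzoxepine
Conditions: CBr4, PPh3, CH2Cl2, 0 °C
Reagents that add atoms: tetrabromomethane, BrC(Br)(Br)Br
Why: The Appel reaction should convert the unhindered primary alcohol into the bromide by SN2 displacement of the oxyphosphonium group without touching any stereocenter.

Compound list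
1 | (S)-4-benzyl-1,3-oxazolidin-2-one | O=C1N[C@@H](Cc2ccccc2)CO1 | starting material
2 | 3-methylbut-2-enoyl chloride | CC(C)=CC(=O)Cl | starting material
3 | (4S)-4-benzyl-3-(3-methylbut-2-enoyl)-1,3-oxazolidin-2-one | CC(C)=CC(=O)N1[C@@H](Cc2ccccc2)COC1=O | intermediate
4 | tert-butyl bromoacetate | CC(C)(C)OC(=O)CBr | starting material
5 | tert-butyl (3S)-3-{[(4S)-4-benzyl-2-oxo-1,3-oxazolidin-3-yl]carbonyl}-4-methylpent-4-enoate | CC(C)(C)OC(=O)C[C@@H](C(C)=C)C(=O)N1[C@@H](Cc2ccccc2)COC1=O | intermediate
6 | tert-butyl (3S)-3-[methoxy(methyl)carbamoyl]-4-methylpent-4-enoate | CC(C)(C)OC(=O)C[C@@H](C(C)=C)C(=O)N(C)OC | intermediate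
7 | tert-butyl (3S)-3-acetyl-4-methylpent-4-enoate | CC(C)(C)OC(=O)C[C@@H](C(C)=C)C(C)=O | intermediate
8 | acrylonitrile | C=CC#N | starting material
9 | tert-butyl (3S)-3-[(2S)-4-cyano-2-hydroxybutan-2-yl]-4-methylpent-4-enoate (hydroxy nitrile, not isolated) | CC(C)(C)OC(=O)C[C@@H](C(C)=C)[C@@](C)(O)CCC#N | intermediate
10 | tert-butyl 2-[(1S,6S)-6-hydroxy-3-imino-2,2,6-trimethylcyclohexyl]acetate (ketimine, not isolated) | CC(C)(C)OC(=O)C[C@H]1C(C)(C)C(=N)CC[C@]1(C)O | intermediate
11 | tert-butyl 2-[(1S,6S)-6-hydroxy-2,2,6-trimethyl-3-oxocyclohexyl]acetate | CC(C)(C)OC(=O)C[C@H]1C(C)(C)C(=O)CC[C@]1(C)O | intermediate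
12 | tert-butyl 2-[(1S,6S)-3-hydrazinylidene-6-hydroxy-2,2,6-trimethylcyclohexyl]acetate (hydrazone, not isolated) | CC(C)(C)OC(=O)C[C@H]1C(C)(C)C(=NN)CC[C@]1(C)O | intermediate
13 | tert-butyl 2-[(1S,6S)-3-bromo-6-hydroxy-2,2,6-trimethylcyclohex-3-en-1-yl]acetate | CC(C)(C)OC(=O)C[C@H]1C(C)(C)C(Br)=CC[C@]1(C)O | intermediate
14 | tert-butyl 2-[(1S,3S,6S)-3-bromo-6-hydroxy-2,2,6-trimethylcyclohexyl]acetate | CC(C)(C)OC(=O)C[C@H]1C(C)(C)[C@@H](Br)CC[C@]1(C)O | intermediate
15 | tert-butyl 2-[(1S,3S,6S)-3-bromo-2,2,6-trimethyl-6-(trimethylsilyloxy)cyclohexyl]acetate | CC(C)(C)OC(=O)C[C@H]1C(C)(C)[C@@H](Br)CC[C@]1(C)O[Si](C)(C)C | intermediate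
16 | 2-[(1S,3S,6S)-3-bromo-2,2,6-trimethyl-6-(trimethylsilyloxy)cyclohexyl]acetaldehyde | O=CC[C@H]1C(C)(C)[C@@H](Br)CC[C@]1(C)O[Si](C)(C)C | intermediate
17 | methyl 2-[bis(2,2,2-trifluoroethoxy)phosphoryl]propanoate | COC(=O)C(C)P(=O)(OCC(F)(F)F)OCC(F)(F)F | starting material
18 | methyl (2Z)-4-[(1S,3S,6S)-3-bromo-2,2,6-trimethyl-6-(trimethylsilyloxy)cyclohexyl]-2-methylbut-2-enoate | COC(=O)/C(C)=C\C[C@H]1C(C)(C)[C@@H](Br)CC[C@]1(C)O[Si](C)(C)C | intermediate
19 | (3Z)-5-[(1S,3S,6S)-3-bromo-2,2,6-trimethyl-6-(trimethylsilyloxy)cyclohexyl]-1-chloro-3-methylpent-3-en-2-one | ClCC(=O)/C(C)=C\C[C@H]1C(C)(C)[C@@H](Br)CC[C@]1(C)O[Si](C)(C)C | intermediate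
20 | (2S,3Z)-5-[(1S,3S,6S)-3-bromo-2,2,6-trimethyl-6-(trimethylsilyloxy)cyclohexyl]-1-chloro-3-methylpent-3-en-2-ol | ClC[C@@H](O)/C(C)=C\C[C@H]1C(C)(C)[C@@H](Br)CC[C@]1(C)O[Si](C)(C)C | intermediate
21 | (1S,2S,4S)-4-bromo-2-[(2Z,4S)-5-chloro-4-hydroxy-3-methylpent-2-en-1-yl]-1,3,3-trimethylcyclohexan-1-ol (diol, not isolated) | ClC[C@@H](O)/C(C)=C\C[C@H]1C(C)(C)[C@@H](Br)CC[C@]1(C)O | intermediate
22 | (1S,2S,4S)-4-bromo-1,3,3-trimethyl-2-{(2Z)-3-[(2S)-oxiran-2-yl]but-2-en-1-yl}cyclohexan-1-ol (epoxy alcohol, not isolated) | O1C[C@@H]1/C(C)=C\C[C@H]2C(C)(C)[C@@H](Br)CC[C@]2(C)O | intermediate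
23 | [(2R,5aS,7S,9aS)-7-bromo-3,6,6,9a-tetramethyl-2,5,5a,6,7,8,9,9a-octahydro-1-benzoxepin-2-yl]methanol | CC1=CC[C@H]2C(C)(C)[C@@H](Br)CC[C@]2(C)O[C@H]1CO | intermediate
24 | palisadin B, (2R,5aS,7S,9aS)-7-bromo-2-(bromomethyl)-3,6,6,9a-tetramethyl-2,5,5a,6,7,8,9,9a-octahydro-1-benzoxepine | CC1=CC[C@H]2C(C)(C)[C@@H](Br)CC[C@]2(C)O[C@H]1CBr | target

Total step count: 14. Longest linear sequence: 14 steps (fully linear, 1 to 24).

Steps most likely to fail

Step 5. Facial selectivity in the ketyl addition may be poor, and the tertiary radical may be reduced (plain hydrogenation of the isopropenyl group) before it closes onto the nitrile. The fallback sets out from 7 and forms the two bonds in separate, polar-then-radical operations with a carbonyl as radical acceptor. The CeCl3-modified Grignard reagent of 2-(2-bromoethyl)-1,3-dioxolane should add to the ketone under the same Felkin–Anh control to give tert-butyl (3S)-3-[(2S)-4-(1,3-dioxolan-2-yl)-2-hydroxybutan-2-yl]-4-methylpent-4-enoate F1. Mild aqueous acid (pyridinium p-toluenesulfonate, acetone–water) should free the aldehyde as the lactol tert-butyl (3S)-3-[(2S)-5-hydroxy-2-methyloxolan-2-yl]-4-methylpent-4-enoate F2. Fe(acac)3/PhSiH3 hydrogen-atom-transfer cyclization of the tertiary radical onto the aldehyde carbon (open form of the lactol) should give tert-butyl 2-[(1S,6S)-3,6-dihydroxy-2,2,6-trimethylcyclohexyl]acetate F3 as either carbinol epimer. Dess–Martin oxidation of the secondary alcohol comes back to the route at 11.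

Step 6. Hydrazone formation at the ketone next to the quaternary carbon may be incomplete, and bromination may run on to the geminal dibromide instead of losing a proton. The fallback sets out from 11 and makes the dibromide on purpose. Hydrazone 12 is isolated and treated with CuBr2 and Et3N to give tert-butyl 2-[(1S,6S)-3,3-dibromo-6-hydroxy-2,2,6-trimethylcyclohexyl]acetate F4. One equivalent of Bu3SnH with Et3B and air at −78 °C should remove one bromine, the bromine-bearing radical taking hydrogen axially, and the route is rejoined at 14 (steps 6 and 7 are bypassed).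

Step 13. The hindered tertiary alkoxide may fail to open the epoxide, or may attack the far alkene carbon (SN2′) and close a five-membered ether instead. The fallback sets out from 18 and closes the ring by direct displacement with the bromide already in place. Bromomethyllithium (CH2Br2, MeLi·LiBr, −78 °C) should give (3Z)-1-bromo-5-[(1S,3S,6S)-3-bromo-2,2,6-trimethyl-6-(trimethylsilyloxy)cyclohexyl]-3-methylpent-3-en-2-one F5. The same (S)-CBS reduction should give (2S,3Z)-1-bromo-5-[(1S,3S,6S)-3-bromo-2,2,6-trimethyl-6-(trimethylsilyloxy)cyclohexyl]-3-methylpent-3-en-2-ol F6. MsCl and Et3N should give (2S,3Z)-1-bromo-5-[(1S,3S,6S)-3-bromo-2,2,6-trimethyl-6-(trimethylsilyloxy)cyclohexyl]-3-methylpent-3-en-2-yl methanesulfonate F7. n-Bu4NF desilylation followed by KOt-Bu should let the tertiary alkoxide displace the allylic mesylate in a 7-exo-tet closure with inversion, which comes back to the route at 24.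

Further compounds
F1 | step 5 | tert-butyl (3S)-3-[(2S)-4-(1,3-dioxolan-2-yl)-2-hydroxybutan-2-yl]-4-methylpent-4-enoate | CC(C)(C)OC(=O)C[C@@H](C(C)=C)[C@@](C)(O)CCC1OCCO1
F2 | step 5 | tert-butyl (3S)-3-[(2S)-5-hydroxy-2-methyloxolan-2-yl]-4-methylpent-4-enoate | CC(C)(C)OC(=O)C[C@@H](C(C)=C)[C@]1(C)CCC(O)O1
F3 | step 5 | tert-butyl 2-[(1S,6S)-3,6-dihydroxy-2,2,6-trimethylcyclohexyl]acetate | CC(C)(C)OC(=O)C[C@H]1C(C)(C)C(O)CC[C@]1(C)O
F4 | step 6 | tert-butyl 2-[(1S,6S)-3,3-dibromo-6-hydroxy-2,2,6-trimethylcyclohexyl]acetate | CC(C)(C)OC(=O)C[C@H]1C(C)(C)C(Br)(Br)CC[C@]1(C)O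
F5 | step 13 | (3Z)-1-bromo-5-[(1S,3S,6S)-3-bromo-2,2,6-trimethyl-6-(trimethylsilyloxy)cyclohexyl]-3-methylpent-3-en-2-one | BrCC(=O)/C(C)=C\C[C@H]1C(C)(C)[C@@H](Br)CC[C@]1(C)O[Si](C)(C)C
F6 | step 13 | (2S,3Z)-1-bromo-5-[(1S,3S,6S)-3-bromo-2,2,6-trimethyl-6-(trimethylsilyloxy)cyclohexyl]-3-methylpent-3-en-2-ol | BrC[C@@H](O)/C(C)=C\C[C@H]1C(C)(C)[C@@H](Br)CC[C@]1(C)O[Si](C)(C)C
F7 | step 13 | (2S,3Z)-1-bromo-5-[(1S,3S,6S)-3-bromo-2,2,6-trimethyl-6-(trimethylsilyloxy)cyclohexyl]-3-methylpent-3-en-2-yl methanesulfonate | BrC[C@@H](OS(C)(=O)=O)/C(C)=C\C[C@H]1C(C)(C)[C@@H](Br)CC[C@]1(C)O[Si](C)(C)C
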